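## Analysis of the target

The target 25 is a 2,4-disubstituted chroman (O1, C2, C3, C4, C4a, C8a). Ring A is a phloroglucinol nucleus whose three oxygens are all different: O1 is the ring ether, the C5 oxygen is a free phenol and the C7 oxygen is a methyl ether. C8, between O1 and the methoxy group, carries the (E)-4-hydroxycinnamoyl ketone. C2 bears a 4-hydroxyphenyl ring, and C4 bears the chain C1''H2–C2''H(OH)–CH2–CH2–(4-hydroxyphenyl). There are three stereocentres, C2 (R), C4 (S) and C2'' (R). C2 and C4 are trans on the pyran ring, while C4 and C2'' are 1,3-related across an open-chain CH2 with no ring to relay one into the other. The C2–O1 bond is a para-oxybenzylic aryl ether: it ionises under acid and can open through a para-quinone methide under base once the phenol is free, the more easily with the ketone at C8. The enone and the electron-rich ring A are further sensitive sites. The hard points are the remote C4/C2'' relation and the regiochemistry of ring A: C8 against C6, and a methyl group on the oxygen ortho to the ketone, the one that normally resists alkylation. The strategy rests on one feature: C2 binds oxygen reversibly, so if C2 is bonded to the C2'' oxygen instead of O1, the atoms C2–C3–C4–C1''–C2''–O form an oxane with all three substituents cis and equatorial.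

## Retrosynthetic reasoning

Target 25 to protected chalcone 24. The five hydroxyls are masked as silyl ethers (four aryl TIPS ethers, one alkyl TES ether), so the last step is a single buffered fluoride treatment. Nothing but O–Si bonds is cut, which keeps the base-sensitive C2–O1 bond and the enone away from any other late reagent.

24 to chroman 18 and Weinreb amide 21. The C8–C(=O) bond is cut. C8 is the only ring A carbon lying between two coordinating ether oxygens (the C7 methoxy group and O1), so it can be metalated selectively (aryllithium 22) when the C5 oxygen carries a bulky, non-coordinating silyl group. Amide 21 brings the whole enone with its E-geometry and stops at the ketone stage. 21 comes from acid 19 in two steps via 20.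

18 to 16 to chroman diol 15. The silyl groups at the C5 and C2'' oxygens and the methyl group at the C7 oxygen are removed in thought. The methyl group must enter before the ketone: once C8 is acylated, the C7 oxygen is the hydrogen-bonded ortho-hydroxyl of an aryl ketone and the least reactive. In 15 the two phenols differ only in their surroundings (C7-OH between two ring hydrogens, C5-OH peri to C4), and that difference has to carry the selectivity.

15 to oxane triol 14. The C2–O1 bond is cut and C2 is reconnected to the C2'' oxygen. Forward, acid ionises the benzylic C–O bond of the oxane and an ortho hydroxyl of ring A takes up the cation. This must be done while ring A is still a bare, symmetric triol: both ortho hydroxyls are then equivalent, and none is tied up in a hydrogen bond to a ketone. The step is reversible, so C2 settles in the more stable 2,4-trans arrangement.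

14 to 13 to α-acetoxy ether 11 and arene 12. After the benzyl ethers are put back (13), the C4–C4a and C2–C3 bonds are cut. This is the key disconnection: the oxane is made by a Prins ring closure of the oxocarbenium ion from 11, and the ring cation is captured by the threefold-symmetric arene 12. The cut is made here because the chair closure fixes the arene-bearing carbon and the carbinol carbon relative to each other, which is exactly the C4/C2'' relation of 25. Benzyl ethers are used on the arene so that it reacts only through carbon.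

11 to ester 9 to alcohol 5 and acid 8. The acetal carbon of 11 is the carbonyl carbon of ester 9 (reduction and trapping of the hemiacetal 10), and 9 is cut at the ester C–O bond. This places the electron-rich aryl group on the acetal carbon and leaves the only stereocentre in 5.

5 to aldehyde 3 to 2 to 1; 8 from 6. The C–C bond between the carbinol carbon and the allyl group is cut; an asymmetric allylboration of 3 sets the (R)-carbinol, from which all other centres follow. 3 comes from ester 1 by silylation and partial reduction; 8 comes from 6 by silylation.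

## Alternatives that were turned down

Alternative 1: aryne O-arylation with Michael capture. The cuts are O1–C8a and C4–C4a, both at ring A. Forward, CsF releases 3-benzyloxy-5-methoxybenzyne (A2); the alkoxide of the (R)-hydroxy dienone A3 adds at the future C8a, and the aryl anion at C4a closes onto the dienone β-carbon to give the 2,4-trans flavan A1.
- For it: the pyran ring and both ring A bonds form in one operation, the alkoxy group of A2 fixes the regiochemistry, and the C5/C7 oxygens arrive already differentiated (benzyl against methyl). On that last point it is stronger than the chosen route.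
- Against it: a secondary alkoxide adds sluggishly to an aryne, and the aryl anion is protonated by any O–H before it can cyclise. A3 is a δ-hydroxy enone that can lose water under basic fluoride, and it offers two Michael positions. C4 would be controlled only by the remote C2 centre.
- A1 still lacks C2'': the side-chain ketone has to be reduced to the (R)-alcohol with the C4 centre across a CH2, and its alkene has to be saturated selectively.
- Comparison: the chosen route sets C4 and C2'' together in a chair and gets C2 by equilibration. It pays for this with a later O-methylation that has to be selective.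

Alternative 2: oxidative benzylic C–H etherification. The cut is O1–C2 in a 1,3-diarylpropane. Forward, DDQ abstracts hydride from the para-benzyloxybenzylic CH2 of A5, and the ring A phenol adds to the cation to give the 8-acetyl flavan A4.
- For it: ring A is complete before ring closure (acetyl at C8, methoxy at C7), so no late metalation and no selective methylation are needed. Here it is stronger than the chosen route.
- Against it: A5 must already hold C4 and C2'', two centres 1,3 across a chain, which have to be made by separate and longer chemistry. The attacking phenol is hydrogen-bonded to the acetyl group and is a poor nucleophile. DDQ can also take the tertiary benzylic hydrogen at C4 next to the trioxygenated ring. The product's C2–H is more oxidisable than the CH2 of the substrate, so over-oxidation is likely. The benzyl ether must later be removed in the presence of the chalcone alkene.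
- Comparison: the chosen route reaches both stereocentres in one step from a single carbinol and needs no oxidant near ring A.

Alternative 3: ortho-quinone methide [4+2]. The cuts are C3–C4 and O1–C2. Forward, a chiral phosphoric acid dehydrates the ortho-hydroxybenzylic alcohol A7 to its quinone methide, which adds the styrene A8 to give chroman A6 with a free C5 hydroxyl.
- For it: it is the most direct construction, two bonds and the ring in one step with polarity-fixed regiochemistry. The C7 methyl ether of A7 can be placed reliably on the para hydroxyl of a chelated trihydroxyaryl carbonyl precursor. On both points it is as strong as or stronger than the chosen route.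
- Against it: the new C4 centre must be set against the acyclic C2'' centre across a CH2, where induction is weak, so the catalyst has to do all the work. Such cycloadditions normally favour the endo, 2,4-cis product, while the target is trans. A quinone methide with an alkyl group bearing β-hydrogens on the methide carbon tautomerises readily to the vinylphenol.
- Comparison: the chosen route gets C4/C2'' from a chair and the trans relation from thermodynamics, at the price of more steps after the key step.

Key step: step 7

## Route

Assumption: arene 12 and the allylborane of step 3 are purchased reagents. Chroman locants (C2–C8a, C1''–C4'') are used for the corresponding atoms throughout; the oxanes 13 and 14 are named with oxane locants.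

Step 1
Reactants: 1 methyl 3-(4-hydroxyphenyl)propanoate
Product: 2 methyl 3-[4-(triisopropylsilyloxy)phenyl]propanoate
Conditions: TIPSCl, imidazole, DMF, 25 °C
Reagents that add atoms: triisopropylsilyl chloride, CC(C)[Si](Cl)(C(C)C)C(C)C
Why: Silyl ether formation at the phenol; the TIPS ether is chosen because it withstands i-Bu2AlH, Me3SiOTf, acid, K2CO3 and n-BuLi later in the route.

Step 2
Reactants: 2 methyl 3-[4-(triisopropylsilyloxy)phenyl]propanoate
Product: 3 3-[4-(triisopropylsilyloxy)phenyl]propanal
Conditions: i-Bu2AlH (1.1 equiv), CH2Cl2, −78 °C; aq. potassium sodium tartrate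
Reagents that add atoms: none
Why: Partial reduction of a methyl ester; the aluminium hemiacetal is stable at −78 °C and collapses to the aldehyde only on work-up.

Step 3
Reactants: 3 3-[4-(triisopropylsilyloxy)phenyl]propanal
Product: 5 (3R)-1-[4-(triisopropylsilyloxy)phenyl]hex-5-en-3-ol, via borinate ester 4 (not isolated)
Conditions: (−)-Ipc2B(allyl) (isopinocampheyl groups from (+)-α-pinene), Et2O, −78 °C; then NaBO3·4H2O, THF–H2O, 25 °C
Reagents that add atoms: (−)-B-allyldiisopinocampheylborane, C=CCB([C@H]1[C@H](C)[C@H]2C[C@@H](C1)C2(C)C)[C@H]1[C@H](C)[C@H]2C[C@@H](C1)C2(C)C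
Why: Brown asymmetric allylboration through a chair Zimmerman–Traxler transition state; this enantiomer of the reagent delivers allyl to the Si face of a linear aldehyde, which here gives the (R)-carbinol. The perborate work-up cleaves the B–O and B–C bonds without touching the aryl silyl ether.

Step 4
Reactants: 6 4-hydroxybenzoic acid
Product: 8 4-(triisopropylsilyloxy)benzoic acid, via bis-silylated acid 7 (not isolated)
Conditions: TIPSCl (2.2 equiv), imidazole, DMF, 25 °C; then AcOH–THF–H2O, 25 °C
Reagents that add atoms: triisopropylsilyl chloride, CC(C)[Si](Cl)(C(C)C)C(C)C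
Why: Silylation of phenol and acid followed by selective hydrolysis of the silyl ester, which is far more labile than the aryl silyl ether.

Step 5
Reactants: 5 (3R)-1-[4-(triisopropylsilyloxy)phenyl]hex-5-en-3-ol; 8 4-(triisopropylsilyloxy)benzoic acid
Product: 9 (3R)-1-[4-(triisopropylsilyloxy)phenyl]hex-5-en-3-yl 4-(triisopropylsilyloxy)benzoate
Conditions: DCC, DMAP (0.2 equiv), CH2Cl2, 0 → 25 °C
Reagents that add atoms: none
Why: Steglich esterification of a secondary alcohol; the carbinol C–O bond is not broken, so the configuration is kept.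

Step 6
Reactants: 9 (3R)-1-[4-(triisopropylsilyloxy)phenyl]hex-5-en-3-yl 4-(triisopropylsilyloxy)benzoate
Product: 11 {[(3R)-1-[4-(triisopropylsilyloxy)phenyl]hex-5-en-3-yl]oxy}[4-(triisopropylsilyloxy)phenyl]methyl acetate (both acetal epimers), via aluminium hemiacetal 10 (not isolated)
Conditions: i-Bu2AlH (2 equiv), CH2Cl2, −78 °C; then pyridine, DMAP, Ac2O, −78 → −20 °C
Reagents that add atoms: acetic anhydride, CC(=O)OC(C)=O
Why: Reductive acetylation of an ester: the aluminium hemiacetal is acetylated in the cold before it can collapse to the aldehyde. The α-acetoxy ether of an electron-rich aryl group ionises easily, so it should be used crude or after filtration through base-washed silica.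

Step 7
Reactants: 11 the α-acetoxy ether; 12 1,3,5-tris(benzyloxy)benzene
Product: 13 (2R,4S,6R)-2-[4-(triisopropylsilyloxy)phenyl]-4-[2,4,6-tris(benzyloxy)phenyl]-6-{2-[4-(triisopropylsilyloxy)phenyl]ethyl}oxane (all-cis)
Conditions: 12 (2 equiv), Me3SiOTf (1.2 equiv), 2,6-di-tert-butyl-4-methylpyridine (1.5 equiv), CH2Cl2 (0.01 M), −78 → −40 °C; aq. NaHCO3
Reagents that add atoms: none
Why: Me3SiOTf silylates the acetate of 11 and releases the (E)-oxocarbenium ion conjugated with the silyloxyphenyl ring; the terminal alkene carbon attacks the acetal carbon through a chair in which the aryl group and the arylethyl chain are both equatorial, which forms C2–C3 and closes the oxane (6-endo-trig with respect to the alkene, a cation–olefin Prins closure). The resulting 4-oxanyl cation is captured by 12 along the equatorial trajectory to form C4–C4a, and loss of the ring proton to the hindered pyridine restores the arene (Friedel–Crafts alkylation). The closest known reaction type is the segment-coupling Prins cyclisation of α-acetoxy ethers terminated by Friedel–Crafts capture with trialkoxybenzenes. The aryl-bearing carbon is set cis to the C6 chain by the chair with an E-oxocarbenium ion and the C4 centre by equatorial capture, so both follow from the (R)-carbinol of 5 and the ring is all-cis; in this ring the arene-bearing carbon and the carbinol carbon already have the relation of C4 and C2'' of 25. Three selectivities are needed: ring closure must outrun bimolecular attack of 12 on the open oxocarbenium ion (helped by the unimolecular chair closure, high dilution and only 2 equiv of 12); the arene must outrun return of acetate or triflate (12 is a strong neutral π-nucleophile, and attack through its ether oxygens is reversible and unproductive); and the arene must react at one site only, which its threefold symmetry guarantees. The acetal carbon of 11 becomes planar, so its epimer mixture does not matter; because the electron-rich aryl group sits on the acetal carbon and not on the carbinol carbon, an oxonia-Cope shift leads back to the same ion and the carbinol centre should be kept, while the base keeps TfOH from opening the product at its benzylic C–O bond.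

Step 8
Reactants: 13 the tribenzyl oxane
Product: 14 2-[(2R,4S,6R)-2-[4-(triisopropylsilyloxy)phenyl]-6-{2-[4-(triisopropylsilyloxy)phenyl]ethyl}oxan-4-yl]benzene-1,3,5-triol
Conditions: H2 (1 atm), Pd/C, EtOAc, 25 °C
Reagents that add atoms: none
Why: Hydrogenolysis of aryl benzyl ethers, which are cleaved much faster than the cyclic benzylic ether of the oxane; there is no alkene in the molecule and aryl TIPS ethers are inert.

Step 9
Reactants: 14 the oxane triol
Product: 15 (2R,4S)-4-{(2R)-2-hydroxy-4-[4-(triisopropylsilyloxy)phenyl]butyl}-2-[4-(triisopropylsilyloxy)phenyl]chromane-5,7-diol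
Conditions: TsOH·H2O (0.2 equiv), CH2Cl2 (0.005 M), 0 → 25 °C
Reagents that add atoms: none
Why: Acid-catalysed transposition of a para-oxybenzylic ether: protonation of the ring oxygen and ionisation at the silyloxybenzylic carbon give a stabilised cation, which either ortho hydroxyl of the symmetric triol (the two are equivalent) captures in a six-membered closure. The process is reversible, so the new C2 centre settles under thermodynamic control with the aryl group equatorial and the C4 substituent pseudoaxial, away from the peri C5 hydroxyl, i.e. 2,4-trans; C4 and C2'' are not touched. High dilution suppresses intermolecular C-benzylation of ring A.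

Step 10
Reactants: 15 the chroman-5,7-diol
Product: 16 (2R,4S)-4-{(2R)-2-hydroxy-4-[4-(triisopropylsilyloxy)phenyl]butyl}-7-methoxy-2-[4-(triisopropylsilyloxy)phenyl]chroman-5-ol
Conditions: MeI (1.05 equiv), K2CO3 (1.1 equiv), acetone, 0 → 25 °C
Reagents that add atoms: iodomethane, CI
Why: Williamson O-methylation with a limiting amount of MeI: the C7 hydroxyl lies between two ring hydrogens, whereas the C5 hydroxyl is peri to C4 and its pseudoaxial side chain, so the C7 phenoxide should react preferentially; K2CO3 does not deprotonate the aliphatic hydroxyl. The methyl group has to enter here, because after acylation at C8 the C7 oxygen would be a hydrogen-bonded ortho-hydroxyl and the least reactive.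

Step 11
Reactants: 16 the 7-methoxychroman-5-ol
Product: 18 (2R,4R)-7-methoxy-4-{(2R)-2-(triethylsilyloxy)-4-[4-(triisopropylsilyloxy)phenyl]butyl}-5-(triisopropylsilyloxy)-2-[4-(triisopropylsilyloxy)phenyl]chromane (the C4 descriptor changes only because silylation raises the CIP rank of the side chain; the geometry is unchanged), via phenol silyl ether 17 (not isolated)
Conditions: TIPSCl (1.3 equiv), imidazole, DMF, 25 °C; then Et3SiCl (1.5 equiv), 0 → 25 °C
Reagents that add atoms: triisopropylsilyl chloride, CC(C)[Si](Cl)(C(C)C)C(C)C; triethylsilyl chloride, CC[Si](Cl)(CC)CC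
Why: Silyl ether formation in two stages: TIPSCl/imidazole silylates the phenol much faster than the secondary alcohol, and Et3SiCl then caps the alcohol. The bulky, non-coordinating TIPS ether at C5 shields C6 for the metalation, and the TES ether is chosen because it leaves under the buffered fluoride of the last step.

Step 12
Reactants: 19 (E)-3-(4-hydroxyphenyl)prop-2-enoic acid
Product: 20 (E)-3-(4-hydroxyphenyl)-N-methoxy-N-methylprop-2-enamide
Conditions: MeNH(OMe)·HCl, EDC·HCl, HOBt (cat.), N-methylmorpholine, DMF, 0 → 25 °C
Reagents that add atoms: N,O-dimethylhydroxylamine hydrochloride, CNOC.Cl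
Why: Carbodiimide amide coupling; the amine reacts with the activated ester much faster than the free phenol does, and the E-alkene of the commercial acid is carried through.

Step 13
Reactants: 20 the phenolic Weinreb amide
Product: 21 (E)-N-methoxy-N-methyl-3-[4-(triisopropylsilyloxy)phenyl]prop-2-enamide
Conditions: TIPSCl, imidazole, DMF, 25 °C
Reagents that add atoms: triisopropylsilyl chloride, CC(C)[Si](Cl)(C(C)C)C(C)C
Why: Silyl ether formation; it removes the acidic phenol that would quench the aryllithium in step 14.

Step 14
Reactants: 18 the fully protected chroman; 21 the silylated Weinreb amide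
Product: 24 (E)-1-[(2R,4R)-7-methoxy-4-{(2R)-2-(triethylsilyloxy)-4-[4-(triisopropylsilyloxy)phenyl]butyl}-5-(triisopropylsilyloxy)-2-[4-(triisopropylsilyloxy)phenyl]chroman-8-yl]-3-[4-(triisopropylsilyloxy)phenyl]prop-2-en-1-one, via aryllithium 22 (not isolated), via tetrahedral lithium adduct 23 (not isolated)
Conditions: n-BuLi (1.2 equiv), TMEDA (1.2 equiv), THF, 0 °C; then 21 (1.5 equiv), −78 → 0 °C; aq. NH4Cl
Reagents that add atoms: none
Why: Directed ortho-metalation followed by Weinreb ketone synthesis: C8–H is the only ring position between two coordinating ether oxygens (the methoxy group and O1), whereas C6 is shielded by the TIPS ether, so lithiation should occur at C8. The aryllithium adds 1,2 to the amide and the chelated adduct holds until the quench, which prevents over-addition and leaves the E-alkene untouched.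

Step 15
Reactants: 24 the protected chalcone
Product: 25 (E)-1-[(2R,4S)-5-hydroxy-4-[(2R)-2-hydroxy-4-(4-hydroxyphenyl)butyl]-2-(4-hydroxyphenyl)-7-methoxychroman-8-yl]-3-(4-hydroxyphenyl)prop-2-en-1-one
Conditions: Bu4NF (6 equiv), AcOH (6 equiv), THF, 0 → 25 °C
Reagents that add atoms: none
Why: Fluoride-mediated cleavage of the four aryl TIPS ethers and the TES ether. Acetic acid keeps the liberated phenols protonated; a free phenoxide para to C2 could otherwise open the pyran ring through a para-quinone methide (the C8 ketone makes O1 a good leaving group) and erode C2 or allow oxa-Michael closure onto the enone.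

## Compound list

1 | methyl 3-(4-hydroxyphenyl)propanoate | COC(=O)CCc1ccc(O)cc1 | starting material
2 | methyl 3-[4-(triisopropylsilyloxy)phenyl]propanoate | COC(=O)CCc1ccc(O[Si](C(C)C)(C(C)C)C(C)C)cc1 | intermediate
3 | 3-[4-(triisopropylsilyloxy)phenyl]propanal | O=CCCc1ccc(O[Si](C(C)C)(C(C)C)C(C)C)cc1 | intermediate
4 | diisopinocampheylborinate of alcohol 5 | C=CC[C@H](OB([C@H]1[C@H](C)[C@H]2C[C@@H](C1)C2(C)C)[C@H]1[C@H](C)[C@H]2C[C@@H](C1)C2(C)C)CCc1ccc(O[Si](C(C)C)(C(C)C)C(C)C)cc1 | intermediate (not isolated)
5 | (3R)-1-[4-(triisopropylsilyloxy)phenyl]hex-5-en-3-ol | C=CC[C@H](O)CCc1ccc(O[Si](C(C)C)(C(C)C)C(C)C)cc1 | intermediate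
6 | 4-hydroxybenzoic acid | OC(=O)c1ccc(O)cc1 | starting material
7 | triisopropylsilyl 4-(triisopropylsilyloxy)benzoate | CC(C)[Si](OC(=O)c1ccc(O[Si](C(C)C)(C(C)C)C(C)C)cc1)(C(C)C)C(C)C | intermediate (not isolated)
8 | 4-(triisopropylsilyloxy)benzoic acid | OC(=O)c1ccc(O[Si](C(C)C)(C(C)C)C(C)C)cc1 | intermediate
9 | (3R)-1-[4-(triisopropylsilyloxy)phenyl]hex-5-en-3-yl 4-(triisopropylsilyloxy)benzoate | C=CC[C@H](OC(=O)c1ccc(O[Si](C(C)C)(C(C)C)C(C)C)cc1)CCc1ccc(O[Si](C(C)C)(C(C)C)C(C)C)cc1 | intermediate
10 | diisobutylaluminium hemiacetal of ester 9 | C=CC[C@H](OC(O[Al](CC(C)C)CC(C)C)c1ccc(O[Si](C(C)C)(C(C)C)C(C)C)cc1)CCc1ccc(O[Si](C(C)C)(C(C)C)C(C)C)cc1 | intermediate (not isolated)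
11 | {[(3R)-1-[4-(triisopropylsilyloxy)phenyl]hex-5-en-3-yl]oxy}[4-(triisopropylsilyloxy)phenyl]methyl acetate, both acetal epimers | C=CC[C@H](OC(OC(C)=O)c1ccc(O[Si](C(C)C)(C(C)C)C(C)C)cc1)CCc1ccc(O[Si](C(C)C)(C(C)C)C(C)C)cc1 | intermediate
12 | 1,3,5-tris(benzyloxy)benzene | c1ccc(COc2cc(OCc3ccccc3)cc(OCc3ccccc3)c2)cc1 | starting material
13 | (2R,4S,6R)-2-[4-(triisopropylsilyloxy)phenyl]-4-[2,4,6-tris(benzyloxy)phenyl]-6-{2-[4-(triisopropylsilyloxy)phenyl]ethyl}oxane | O1[C@@H](c2ccc(O[Si](C(C)C)(C(C)C)C(C)C)cc2)C[C@@H](c2c(OCc3ccccc3)cc(OCc3ccccc3)cc2OCc2ccccc2)C[C@H]1CCc1ccc(O[Si](C(C)C)(C(C)C)C(C)C)cc1 | intermediate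
14 | 2-[(2R,4S,6R)-2-[4-(triisopropylsilyloxy)phenyl]-6-{2-[4-(triisopropylsilyloxy)phenyl]ethyl}oxan-4-yl]benzene-1,3,5-triol | O1[C@@H](c2ccc(O[Si](C(C)C)(C(C)C)C(C)C)cc2)C[C@@H](c2c(O)cc(O)cc2O)C[C@H]1CCc1ccc(O[Si](C(C)C)(C(C)C)C(C)C)cc1 | intermediate
15 | (2R,4S)-4-{(2R)-2-hydroxy-4-[4-(triisopropylsilyloxy)phenyl]butyl}-2-[4-(triisopropylsilyloxy)phenyl]chromane-5,7-diol | Oc1cc(O)c2c(c1)O[C@@H](c1ccc(O[Si](C(C)C)(C(C)C)C(C)C)cc1)C[C@@H]2C[C@H](O)CCc1ccc(O[Si](C(C)C)(C(C)C)C(C)C)cc1 | intermediate
16 | (2R,4S)-4-{(2R)-2-hydroxy-4-[4-(triisopropylsilyloxy)phenyl]butyl}-7-methoxy-2-[4-(triisopropylsilyloxy)phenyl]chroman-5-ol | COc1cc(O)c2c(c1)O[C@@H](c1ccc(O[Si](C(C)C)(C(C)C)C(C)C)cc1)C[C@@H]2C[C@H](O)CCc1ccc(O[Si](C(C)C)(C(C)C)C(C)C)cc1 | intermediate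
17 | (2R)-1-[(2R,4S)-7-methoxy-5-(triisopropylsilyloxy)-2-[4-(triisopropylsilyloxy)phenyl]chroman-4-yl]-4-[4-(triisopropylsilyloxy)phenyl]butan-2-ol | COc1cc(O[Si](C(C)C)(C(C)C)C(C)C)c2c(c1)O[C@@H](c1ccc(O[Si](C(C)C)(C(C)C)C(C)C)cc1)C[C@@H]2C[C@H](O)CCc1ccc(O[Si](C(C)C)(C(C)C)C(C)C)cc1 | intermediate (not isolated)
18 | (2R,4R)-7-methoxy-4-{(2R)-2-(triethylsilyloxy)-4-[4-(triisopropylsilyloxy)phenyl]butyl}-5-(triisopropylsilyloxy)-2-[4-(triisopropylsilyloxy)phenyl]chromane | COc1cc(O[Si](C(C)C)(C(C)C)C(C)C)c2c(c1)O[C@@H](c1ccc(O[Si](C(C)C)(C(C)C)C(C)C)cc1)C[C@@H]2C[C@H](O[Si](CC)(CC)CC)CCc1ccc(O[Si](C(C)C)(C(C)C)C(C)C)cc1 | intermediate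
19 | (E)-3-(4-hydroxyphenyl)prop-2-enoic acid | OC(=O)/C=C/c1ccc(O)cc1 | starting material
20 | (E)-3-(4-hydroxyphenyl)-N-methoxy-N-methylprop-2-enamide | CON(C)C(=O)/C=C/c1ccc(O)cc1 | intermediate
21 | (E)-N-methoxy-N-methyl-3-[4-(triisopropylsilyloxy)phenyl]prop-2-enamide | CON(C)C(=O)/C=C/c1ccc(O[Si](C(C)C)(C(C)C)C(C)C)cc1 | intermediate
22 | 8-lithio derivative of chroman 18 | COc1cc(O[Si](C(C)C)(C(C)C)C(C)C)c2c(c1[Li])O[C@@H](c1ccc(O[Si](C(C)C)(C(C)C)C(C)C)cc1)C[C@@H]2C[C@H](O[Si](CC)(CC)CC)CCc1ccc(O[Si](C(C)C)(C(C)C)C(C)C)cc1 | intermediate (not isolated)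
23 | lithium alkoxide of the N-methoxy-N-methyl hemiaminal from 22 and 21 | COc1cc(O[Si](C(C)C)(C(C)C)C(C)C)c2c(c1C(O[Li])(N(C)OC)/C=C/c1ccc(O[Si](C(C)C)(C(C)C)C(C)C)cc1)O[C@@H](c1ccc(O[Si](C(C)C)(C(C)C)C(C)C)cc1)C[C@@H]2C[C@H](O[Si](CC)(CC)CC)CCc1ccc(O[Si](C(C)C)(C(C)C)C(C)C)cc1 | intermediate (not isolated)
24 | (E)-1-[(2R,4R)-7-methoxy-4-{(2R)-2-(triethylsilyloxy)-4-[4-(triisopropylsilyloxy)phenyl]butyl}-5-(triisopropylsilyloxy)-2-[4-(triisopropylsilyloxy)phenyl]chroman-8-yl]-3-[4-(triisopropylsilyloxy)phenyl]prop-2-en-1-one | COc1cc(O[Si](C(C)C)(C(C)C)C(C)C)c2c(c1C(=O)/C=C/c1ccc(O[Si](C(C)C)(C(C)C)C(C)C)cc1)O[C@@H](c1ccc(O[Si](C(C)C)(C(C)C)C(C)C)cc1)C[C@@H]2C[C@H](O[Si](CC)(CC)CC)CCc1ccc(O[Si](C(C)C)(C(C)C)C(C)C)cc1 | intermediate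
25 | (E)-1-[(2R,4S)-5-hydroxy-4-[(2R)-2-hydroxy-4-(4-hydroxyphenyl)butyl]-2-(4-hydroxyphenyl)-7-methoxychroman-8-yl]-3-(4-hydroxyphenyl)prop-2-en-1-one | COc1cc(O)c2c(c1C(=O)/C=C/c1ccc(O)cc1)O[C@@H](c1ccc(O)cc1)C[C@@H]2C[C@H](O)CCc1ccc(O)cc1 | target

## Step count and least certain steps

Total: 15 steps. Longest linear sequence: 12 steps (1, 2, 3, 5, 6, 7, 8, 9, 10, 11, 14, 15).

Step 7 (key step). The most likely failure is bimolecular Friedel–Crafts attack of the arene on the open oxocarbenium ion before the ring closes, because the silyloxyphenyl group lengthens the life of that ion. A lesser risk is partial loss of optical purity through ionisation of the product at its benzylic C–O bond. The fallback separates ring closure from arylation. From 11, SnBr4 in CH2Cl2 at −78 °C should close the oxane with bromide capture and no arene present, giving the all-cis 4-bromo-2-[4-(triisopropylsilyloxy)phenyl]-6-{2-[4-(triisopropylsilyloxy)phenyl]ethyl}oxane F1. Arene 12 is brominated with NBS to 2-bromo-1,3,5-tris(benzyloxy)benzene F2 and converted with magnesium into 2,4,6-tris(benzyloxy)phenylmagnesium bromide F3. A Kumada coupling of F1 with F3 catalysed by FeCl3 with TMEDA joins C4 to C4a through the secondary alkyl radical, which should be arylated from the equatorial side. The route is rejoined at 13.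

Step 8. The risk is over-reduction: hydrogenolysis of the benzylic C–O bond of the oxane ring alongside the benzyl ethers. The fallback is a non-reductive debenzylation of 13 with BCl3 and pentamethylbenzene at −78 °C. This Lewis acid also ionises the benzylic ring C–O bond, so debenzylation and transposition would be run as one operation on warming, and the route is rejoined at 15. This fallback makes no new isolated compound (F0).

Step 9. The risks are an equilibrium that stops short of the chroman and intermolecular C-benzylation of the electron-rich ring A by the benzylic cation. The fallback drives the ring opening by silyl transfer. Triol 14 is persilylated with N,O-bis(trimethylsilyl)acetamide to the tris(trimethylsilyl) ether of the oxane triol F4. Catalytic Me3SiOTf in CH2Cl2 at −40 °C then silylates the ring oxygen as the C–O bond ionises, and an ortho silyloxy oxygen closes the chroman with release of the silyl group, giving the tris(trimethylsilyl) ether of the chroman triol F5. The silyl group ends on the more basic alkoxide oxygen, which pulls the equilibrium, and a silylated ring A is a poorer carbon nucleophile. Methanolysis (MeOH, PPTS) returns to the route at 15.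

Step 10. The risk is poor site selectivity between the C7 and C5 hydroxyls, together with double methylation, because the steric difference is modest for a small electrophile. The fallback uses a bulky acyl transfer for the discrimination and exchanges acyl for methyl later.
- From 15, pivaloyl chloride (1 equiv) and Et3N in CH2Cl2 at −40 °C should give the 7-O-pivalate of the chroman diol F6.
- TIPSCl/imidazole and then Et3SiCl give the 7-O-pivaloyl 5-O-TIPS 2''-O-TES chroman F7.
- i-Bu2AlH at −78 °C removes the pivalate to give the 7-hydroxy 5-O-TIPS 2''-O-TES chroman F8.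
- MeI and K2CO3 in acetone methylate the only free phenol, and the route is rejoined at 18.

Step 14. The risk is metalation at the wrong site (C6 next to the silyl ether, or the benzylic C2–H) or attack of the base on silicon. The fallback fixes the site by halogenation. From 18, NBS in CH2Cl2 at 0 °C should brominate C8, since C6 is shielded by the TIPS ether, giving the 8-bromo derivative of chroman 18 F9. Bromine–lithium exchange with t-BuLi (2 equiv) in THF at −78 °C gives aryllithium 22, where the route is rejoined.

## Further compounds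

F1 | step 7 | all-cis 4-bromo-2-[4-(triisopropylsilyloxy)phenyl]-6-{2-[4-(triisopropylsilyloxy)phenyl]ethyl}oxane | O1[C@@H](c2ccc(O[Si](C(C)C)(C(C)C)C(C)C)cc2)C[C@@H](Br)C[C@H]1CCc1ccc(O[Si](C(C)C)(C(C)C)C(C)C)cc1
F2 | step 7 | 2-bromo-1,3,5-tris(benzyloxy)benzene | Brc1c(OCc2ccccc2)cc(OCc2ccccc2)cc1OCc1ccccc1
F3 | step 7 | 2,4,6-tris(benzyloxy)phenylmagnesium bromide | Br[Mg]c1c(OCc2ccccc2)cc(OCc2ccccc2)cc1OCc1ccccc1
F0 | step 8 | none | none
F4 | step 9 | tris(trimethylsilyl) ether of oxane triol 14 | O1[C@@H](c2ccc(O[Si](C(C)C)(C(C)C)C(C)C)cc2)C[C@@H](c2c(O[Si](C)(C)C)cc(O[Si](C)(C)C)cc2O[Si](C)(C)C)C[C@H]1CCc1ccc(O[Si](C(C)C)(C(C)C)C(C)C)cc1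
F5 | step 9 | tris(trimethylsilyl) ether of chroman triol 15 | C[Si](C)(C)Oc1cc(O[Si](C)(C)C)c2c(c1)O[C@@H](c1ccc(O[Si](C(C)C)(C(C)C)C(C)C)cc1)C[C@@H]2C[C@H](O[Si](C)(C)C)CCc1ccc(O[Si](C(C)C)(C(C)C)C(C)C)cc1
F6 | step 10 | 7-O-pivalate of chroman diol 15 | CC(C)(C)C(=O)Oc1cc(O)c2c(c1)O[C@@H](c1ccc(O[Si](C(C)C)(C(C)C)C(C)C)cc1)C[C@@H]2C[C@H](O)CCc1ccc(O[Si](C(C)C)(C(C)C)C(C)C)cc1
F7 | step 10 | 7-O-pivaloyl 5-O-triisopropylsilyl 2''-O-triethylsilyl chroman | CC(C)(C)C(=O)Oc1cc(O[Si](C(C)C)(C(C)C)C(C)C)c2c(c1)O[C@@H](c1ccc(O[Si](C(C)C)(C(C)C)C(C)C)cc1)C[C@@H]2C[C@H](O[Si](CC)(CC)CC)CCc1ccc(O[Si](C(C)C)(C(C)C)C(C)C)cc1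
F8 | step 10 | 7-hydroxy 5-O-triisopropylsilyl 2''-O-triethylsilyl chroman | Oc1cc(O[Si](C(C)C)(C(C)C)C(C)C)c2c(c1)O[C@@H](c1ccc(O[Si](C(C)C)(C(C)C)C(C)C)cc1)C[C@@H]2C[C@H](O[Si](CC)(CC)CC)CCc1ccc(O[Si](C(C)C)(C(C)C)C(C)C)cc1
F9 | step 14 | 8-bromo derivative of chroman 18 | COc1cc(O[Si](C(C)C)(C(C)C)C(C)C)c2c(c1Br)O[C@@H](c1ccc(O[Si](C(C)C)(C(C)C)C(C)C)cc1)C[C@@H]2C[C@H](O[Si](CC)(CC)CC)CCc1ccc(O[Si](C(C)C)(C(C)C)C(C)C)cc1
A1 | alternative 1 | (E)-1-[(2R,4R)-5-benzyloxy-7-methoxy-2-[4-(methoxymethoxy)phenyl]chroman-4-yl]-4-[4-(methoxymethoxy)phenyl]but-3-en-2-one (2,4-trans) | COc1cc(OCc3ccccc3)c2c(c1)O[C@@H](c1ccc(OCOC)cc1)C[C@@H]2CC(=O)/C=C/c1ccc(OCOC)cc1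
A2 | alternative 1 | 3-benzyloxy-5-methoxybenzyne | COC1=CC#CC(OCc2ccccc2)=C1
A3 | alternative 1 | (1E,4E,7R)-7-hydroxy-1,7-bis[4-(methoxymethoxy)phenyl]hepta-1,4-dien-3-one | O[C@@H](c1ccc(OCOC)cc1)C/C=C/C(=O)/C=C/c1ccc(OCOC)cc1
A4 | alternative 2 | (2R)-1-[(2R,4S)-8-acetyl-2-(4-benzyloxyphenyl)-5-(tert-butyldimethylsilyloxy)-7-methoxychroman-4-yl]-4-[4-(pivaloyloxy)phenyl]butan-2-yl acetate | COc1cc(O[Si](C)(C)C(C)(C)C)c2c(c1C(C)=O)O[C@@H](c1ccc(OCc3ccccc3)cc1)C[C@@H]2C[C@H](OC(C)=O)CCc1ccc(OC(=O)C(C)(C)C)cc1
A5 | alternative 2 | (3R,5R)-5-[3-acetyl-6-(tert-butyldimethylsilyloxy)-2-hydroxy-4-methoxyphenyl]-7-(4-benzyloxyphenyl)-1-[4-(pivaloyloxy)phenyl]heptan-3-yl acetate | COc1cc(O[Si](C)(C)C(C)(C)C)c([C@H](CCc2ccc(OCc3ccccc3)cc2)C[C@H](OC(C)=O)CCc2ccc(OC(=O)C(C)(C)C)cc2)c(O)c1C(C)=O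
A6 | alternative 3 | (2R,4R)-4-{(2R)-2-(tert-butyldimethylsilyloxy)-4-[4-(tert-butyldimethylsilyloxy)phenyl]butyl}-2-[4-(tert-butyldimethylsilyloxy)phenyl]-7-methoxychroman-5-ol (2,4-trans) | COc1cc(O)c2c(c1)O[C@@H](c1ccc(O[Si](C)(C)C(C)(C)C)cc1)C[C@@H]2C[C@H](O[Si](C)(C)C(C)(C)C)CCc1ccc(O[Si](C)(C)C(C)(C)C)cc1
A7 | alternative 3 | 2-{(3R)-3-(tert-butyldimethylsilyloxy)-5-[4-(tert-butyldimethylsilyloxy)phenyl]-1-hydroxypentyl}-5-methoxybenzene-1,3-diol | COc1cc(O)c(C(O)C[C@H](O[Si](C)(C)C(C)(C)C)CCc2ccc(O[Si](C)(C)C(C)(C)C)cc2)c(O)c1
A8 | alternative 3 | 4-(tert-butyldimethylsilyloxy)styrene | C=Cc1ccc(O[Si](C)(C)C(C)(C)C)cc1
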